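The data come from a simulation for an exercise, and the scatter is random.

The vessel was a closed, stirred flask held at constant volume and temperature, and each flask below started from free monomer and initiator. I had two earlier runs to go on.

all flasks: free monomer 0.80 M
- alder: initiator 2.8 mM; run made earlier
- maple: initiator 18 mM; run made earlier
- north-west: initiator 6.0 mM; time 10 min
- south: initiator 2.5 mM; time 10 min
- south-east: initiator 4.0 mM; time 10 min
- north: initiator 8.0 mM; time 10 min
- west: initiator 12 mM; time 10 min
- south-west: initiator 2.0 mM; time 10 min

- alder (time / min: monomer in chains / %): 0.833: 15.5; 1.50: 29.7; 2.50: 43.5; 3.00: 47.9; 4.00: 54.6; 5.00: 58.2
- maple (time / min: monomer in chains / %): 0.833: 60.1; 1.50: 79.2; 2.50: 83.1; 3.00: 83.7; 4.00: 83.8; 5.00: 83.8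

(scatter of a reading: 0.3 percentage points)

- all flasks from highest to lowest amount of monomer in chains, in percent of the free monomer charged, at 10 min (north-west / south / south-east / north / west / south-west)
- the same order at 80 min (north-west / south / south-east / north / west / south-west)
- the amount of monomer in chains, in percent of the free monomer charged of the flask you put first, at 10 min
- the amount of monomer in chains, in percent of the free monomer charged of the flask you put last, at 10 min



The two runs seemed to disagree. Maple, with 18 mM of initiator, stood still at 83.8%, which looks like a limit set by the free monomer, yet alder, with the same 0.80 M of free monomer and 2.8 mM of initiator, looked merely slower at 58.2%, still gaining at 5.00 min.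

I counted half-lives to clear this up. Alder's gain fell from 6.7 percentage points in one minute to 3.6 points in the next, so as a reading the gain halved every 1.12 min. Summing that shrinking tail put alder's ceiling at 62.4%, lower than maple's, so by this reckoning alder was stopping lower, not just running slower.

I treated the tail as pseudo-first-order, with a rate proportional to c(initiator), and kept the tail's half-life times the initiator charge, 3.12 mM·min, as the half-life product. Maple's gap to its plateau closed, as a reading, with a half-life of 0.368 min, twice what the product gives, so I trusted it near alder's charge and not at maple's. South-west, with the longest half-life by this count, 1.56 min, still had 6.41 half-lives in 10 min. I therefore expected the flasks to stand near their ceilings by then and to rank by initiator at both times.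

The forecast put west > north > north-west > south-east > south > south-west at 10 min and west > north > north-west > south-east > south > south-west at 80 min, with 83.7% first and 55% last, on the ground that “Low-initiator flasks stall below equilibrium, so conversion rises with initiator at both times”. My count gave the same order but no figure for either end.

The flasks gave west > north > north-west > south-east > south > south-west at 10 min and west > north > north-west > south-east > south > south-west at 80 min, with west at 80.2% and south-west at 56.4%.

    free monomer + initiator → living end + monomer in chains (k = 0.0328 /M/s)
    2 free monomer → homo dimer (k = 0.00477 /M/s)
    free monomer + living end → monomer in chains + living end, rate k3*[living end]*[free monomer] (k = 3.58 /M/s)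

South-west held 8.13% free monomer at 5.00 min, and 3.20 half-lives from there gave 0.885%, against 0.986% found at 10.0 min. South, from 5.79%, gave 0.362% by the same count, against 0.455%. In south-west, of the turnover up to 10 min, half of the homo dimer step was done by 0.637 min, but half of the chain growth step only by 1.93 min. At 10.0 min in south-west, growth was using free monomer 90 times as fast as homo dimer formation, and that flask held 42.6% of the free monomer charged as homo dimer.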